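The earlier runs and the new flask stem from a simulated flask for an exercise.

In time, the south-east run falls into two stages, a lag and then a rise of target. That run is the flask asked about, followed so far.

| flask | substrate | transfer agent | solid reagent | initiator | remark | time |
|---|---|---|---|---|---|---|
| south-east | 5.0 × 10⁻⁴ M (fed, over 6.0 s) | 0.025 mM | 1.2 equiv | 5 mol% | the very flask that is asked about, followed so far; the fed solution adds 0.10 times the starting volume |  |
| south-west | 7.5 × 10⁻⁴ M (fed, over 6.0 s) | 0.025 mM | 1.2 equiv | 5 mol% | run made earlier; the fed solution adds 0.10 times the starting volume |  |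
| flask | 5.0 × 10⁻⁴ M (fed, over 6.0 s) | 0.0250 mM | 1.20 equiv | 5 mol% | the fed solution adds 0.10 times the starting volume | 30 min |

| run | time / min | target / % | side product / % |
|---|---|---|---|
| south-east | 0.417 | 0 | 0.8 |
| south-east | 0.667 | 0.6 | 2.2 |
| south-east | 1.00 | 0 | 3.0 |
| south-east | 1.50 | 0.6 | 3.3 |
| south-east | 2.50 | 11.1 | 5.5 |
| south-east | 4.00 | 34.2 | 4.1 |
| south-east | 5.00 | 38.9 | 4.9 |
| south-west | 2.50 | 26.0 | 3.3 |
| south-west | 4.00 | 49.2 | 3.0 |
| south-west | 6.00 | 61.7 | 3.5 |
| south-west | 8.00 | 63.4 | 3.6 |
| south-west | 12.0 | 65.1 | 2.7 |
| south-west | 20.0 | 65.2 | 2.5 |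
| south-west | 30.0 | 64.8 | 3.8 |

(each reading ± 0.5 percentage points)

- every charge counts on the volume at the start, and the solution that is fed holds the whole dose
- solid, in amounts per volume of the solution: solid reagent
- what was read earlier has a scatter of 0.5 percentage points, one standard deviation
- at the start none of the solid reagent is in solution
- the reaction counts as stopped when no species that holds the substrate changes by six tenths of a point or more over the second half of the time

- the state of affairs at 30 min: stopped, and by what, or still going (for what has run out or reacted, a solid counts together with what of it has only dissolved) (the partner has run out first / all of the substrate has reacted / it is still moving)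
- target at 30 min, in percent of the substrate charged
- side product at 30 min, in percent of the substrate charged

The lag belongs to side product. The quantity to carry is 5.00% for the asked flask: the transfer ceiling, [transfer agent] charged over [substrate] charged, which counts one side product for each transfer agent. The south-west run has a ceiling of 3.33%, and its readings average 3.20%. The last south-east readings average 4.83%. So side product in the asked flask is put at 5.00%.

The ceiling also sorts the readings. At 1.50 min the south-east run holds side product at 3.3%, below the ceiling, and target at 0.6%. At 2.50 min side product reads 5.5% and target 11.1%, so the readings from there on are taken as the rise.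

The south-west target stays flat from 12.0 min, at 65.1% to 64.8%, although the partner was charged at 1.2 equiv. The stop therefore looks like one on the partner side. Between 4.00 min and 6.00 min the distance to that plateau shrinks at 0.760 min⁻¹.

With the same constant, the south-east readings at 4.00 min and 5.00 min give a plateau of 43.0%. That link is weak, since it rests on a gain of 4.7 percentage points between readings with a scatter of 0.5 points each. The pair from 2.50 min and 5.00 min spans 28 points and gives 43.8%, the number this reckoning commits to.

The forecast says the partner has run out first, with 43% target and 4.8% side product, on the ground that “The shortfall looks like a fixed absolute loss”.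

At 30 min the flask gives: the partner has run out first, with partner at 1.08 × 10⁻⁶ M, solid reagent at 0%, target 43.7% and side product 5.00%. Target moves by 5 points at a substrate charge of 4.71 × 10⁻⁴ M or 5.35 × 10⁻⁴ M, or at an initiator loading of 4.6 mol% or 5.4 mol%. Side product meets the ceiling of 5.00%, stands at 5.00% by 6.00 min, and transfer agent ends at 0% of its charge.

    substrate + initiating radical → capped initiator + first chain carrier (k = 7.20 × 10⁷ M⁻¹ s⁻¹)
    2 idle radical → ended radicals (k = 1.60 × 10⁷ M⁻¹ s⁻¹)
    2 partner → homo dimer (k = 35.0 M⁻¹ s⁻¹)
    initiator → 2 initiating radical (k = 0.00540 s⁻¹)
    2 second chain carrier → ended chains A (k = 1.00 × 10⁸ M⁻¹ s⁻¹)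
    substrate + second chain carrier → by-product + first chain carrier (k = 2.40 × 10⁶ M⁻¹ s⁻¹)
    solid reagent ⇌ partner, rate k7*(cs7 - [partner]) while solid is left; crystals form when [partner] > cs7 (solubility = 0.270 mM, k = 0.0250 s⁻¹)
    partner + first chain carrier → target + second chain carrier (k = 8.80 × 10⁵ M⁻¹ s⁻¹)
    2 first chain carrier → ended chains B (k = 3.00 × 10⁸ M⁻¹ s⁻¹)
    transfer agent + first chain carrier → side product + idle radical (kL = 1.40 × 10⁸ M⁻¹ s⁻¹)

A neighbour charged with 1.0 × 10⁻⁵ M of transfer agent has a ceiling of 2.00%. Its computed side product is 2.00%, with target at 69.8%.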